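The pitfall is to judge partner against its charge, when an order taken at a fixed conversion judges it against what is left.

- Thursday's: substrate 0.30 M; partner 0.15 M; free catalyst 3 mM; the very flask that is asked about, followed so far
- flask: substrate 0.30 M; partner 0.150 M; free catalyst 3.0 mM

- Thursday's (time / h: target / %): 1.50: 5; 3.00: 11; 5.00: 17; 6.00: 18

(standard deviation of a reading: 1.5 percentage points)

- on the list of suspects stand: substrate + free catalyst <-> catalyst intermediate A; catalyst intermediate A -> catalyst intermediate B; partner + catalyst intermediate B -> catalyst intermediate C; catalyst intermediate C -> by-product + catalyst intermediate D; catalyst intermediate D -> free catalyst + target; partner -> decomposed reagent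
- no earlier run changes the charge of free catalyst; that part of a forecast is a guess
- no earlier run changes the charge of partner; that part of a forecast is a guess

- apparent order in free catalyst when 30% of the substrate are converted (percent change of the rate of making target for one percent more free catalyst charged)
- apparent order in partner when 30% of the substrate are converted (percent change of the rate of making target for one percent more partner charged)

Thursday's run is this very flask, and I read a ladder of times from it. Its first 3.00 h make target at about 0.0110 M h⁻¹. On the lowest rung, one turn of the catalyst takes about 0.273 h. On the next rung, the asked conversion needs about 8.18 h at that opening rate, beyond Thursday's last reading at 6.00 h. The turn is far shorter than that time, so I let the catalyst forms keep step with the slow concentrations. Higher up, the partner charge lasts about 13.6 h at the same rate.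

One partner goes with each substrate, so I call the partner charged minus what the asked conversion takes the partner margin, 0.0600 M. Charge and margin differ by a fixed amount, so one percent more charge is 2.50 percent more margin. With a rate first order in partner, that leverage is my order in partner.

I carry the suspected passing of partner into decomposed reagent as a subtraction from the margin, without assuming its size. If an amount L has leaked by then, and more catalyst shortens the time in proportion, my order in free catalyst is one plus L over (margin minus L). With a scatter of 1.5 percentage points, I get no firm size for L from Thursday's readings, so I commit only to an order above one.

The forecast gives 1.1 (0.95 to 1.6) for free catalyst and 2.6 (1.4 to 4.5) for partner, and says of the catalyst order “It rises slightly if decomposition is real”.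

The flask reaches 30% at 9.83 h, with an order of 1.7 in free catalyst and 2.4 in partner.

    substrate + free catalyst ⇌ catalyst intermediate A (K = 0.720 L mol⁻¹, k = 72.0 L mol⁻¹ min⁻¹)
    catalyst intermediate A → catalyst intermediate B (k = 28.0 min⁻¹)
    partner + catalyst intermediate B → catalyst intermediate C (k = 2.10 L mol⁻¹ min⁻¹)
    catalyst intermediate C → by-product + catalyst intermediate D (k = 0.0830 min⁻¹)
    catalyst intermediate D → free catalyst + target (k = 1.20 min⁻¹)
    partner → decomposed reagent (k = 7.90 × 10⁻⁴ min⁻¹)

The leak is the largest single effect shown on both orders. In this flask decomposed reagent already stands at 0.0287 M after 6.00 h, which is 47.8% of the margin but 19.1% of the charge. The same run with that passing taken away gives an order of 1.0 in free catalyst and 0.88 in partner, the latter 0.352 of the leverage.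

(The numbers in the tables are calculated with made-up constants; scatter was added.)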